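**Assumption:** "prenyl" means 3-methylbut-2-en-1-yl throughout, and the stereocentre in the SMILES is read as (3R) (CIP order C2 > C1' > C4 > H).

## Retrosynthetic overview

1. Target 17 comes from methoxyquinone 16 by hydrolysis of the vinylogous methyl ester on ring B.
2. The pyran ring (ring C) is closed last, by Mitsunobu O-alkylation of the ring A phenol in quinone alcohol 15, which comes from hydroquinone 14.
3. Key disconnection C3–C1': the enamine of the ring A aldehyde (used as lactol 8) attacks quinone 12, which serves as an aryl cation equivalent of the electron-rich ring B, and this step sets C3.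
4. Lactol 8 comes from phenol 6 and acrolein; 6 comes from 1,3-dimethoxybenzene by ortho-lithiation/prenylation and meta C–H borylation/oxidation.
5. Quinone 12 comes from 1,2,4-trimethoxybenzene by ortho-lithiation/prenylation and oxidative demethylation. Rings A and B are bought as arenes; ring C is the only ring formed.

## Route

Step 1
Reactants: 1 1,3-dimethoxybenzene; 2 prenyl bromide
Product: 4 1,3-dimethoxy-2-prenylbenzene, via 2,6-dimethoxyphenyllithium 3 (not isolated)
Conditions: n-BuLi (1.1 equiv), THF, 0 °C to rt, 2 h; then 2, 0 °C to rt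
Reagents that add atoms: none
Why: Directed ortho-metalation removes the C2 proton flanked by both methoxy groups, and the aryllithium displaces bromide at the unsubstituted allylic terminus (SN2 alkylation).

Step 2
Reactants: 4 1,3-dimethoxy-2-prenylbenzene
Product: 6 3,5-dimethoxy-4-prenylphenol, via aryl pinacol boronate 5 (not isolated)
Conditions: [Ir(OMe)(cod)]2 (1.5 mol%), 4,4'-di-tert-butyl-2,2'-bipyridine (3 mol%), B2pin2 (0.6 equiv), THF, 80 °C; then NaOH, 30% H2O2, 0 °C to rt
Reagents that add atoms: hydrogen peroxide, OO
Why: Sterically controlled iridium-catalysed aromatic C–H borylation takes the only ring C–H with no ortho substituent (para to the prenyl group), and basic peroxide oxidation of the boronate gives the phenol without touching the trisubstituted alkene.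

Step 3
Reactants: 6 3,5-dimethoxy-4-prenylphenol; 7 acrolein
Product: 8 5,7-dimethoxy-6-prenylchroman-2-ol
Conditions: 6 (1.5 equiv), 7 (1.0 equiv, slow addition), racemic α,α-diphenylprolinol trimethylsilyl ether (10 mol%), PhCO2H (10 mol%), toluene, 0 °C
Reagents that add atoms: none
Why: Iminium-catalysed Friedel–Crafts conjugate alkylation of the electron-rich phenol at one of its two equivalent ortho positions (para is blocked), followed by spontaneous hemiacetalisation to the lactol, whose anomeric carbon is an inconsequential mixture.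

Step 4
Reactants: 9 1,2,4-trimethoxybenzene; 2 prenyl bromide
Product: 11 1,2,4-trimethoxy-3-prenylbenzene, via 2,3,6-trimethoxyphenyllithium 10 (not isolated)
Conditions: n-BuLi (1.1 equiv), THF, 0 °C to rt; then 2, 0 °C to rt
Reagents that add atoms: none
Why: Directed ortho-metalation occurs at C3 between the 2- and 4-methoxy groups, and SN2 alkylation with the primary allylic bromide installs the prenyl group there.

Step 5
Reactants: 11 1,2,4-trimethoxy-3-prenylbenzene
Product: 12 2-methoxy-3-prenyl-1,4-benzoquinone
Conditions: (NH4)2Ce(NO3)6 (2.5 equiv), MeCN/H2O 2:1, 0 °C, 15 min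
Reagents that add atoms: water, O
Why: Oxidative demethylation by tetravalent cerium converts the para-related 1,4-dimethoxy pair into the para-quinone (water attacks the ipso carbons of the arene radical cation, methanol leaves), keeping the 2-methoxy group as a vinylogous ester.

Step 6
Reactants: 8 5,7-dimethoxy-6-prenylchroman-2-ol; 12 2-methoxy-3-prenyl-1,4-benzoquinone
Product: 14 (2R)-2-(2,5-dihydroxy-4-methoxy-3-prenylphenyl)-3-(6-hydroxy-2,4-dimethoxy-3-prenylphenyl)propan-1-ol, via benzofuranol hemiacetal 13 (not isolated)
Conditions: 8 (1.3 equiv), 12 (1.0 equiv), (S)-α,α-diphenylprolinol trimethylsilyl ether (20 mol%), EtOH/H2O 9:1, −20 °C, 24–48 h; then NaBH4, 0 °C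
Reagents that add atoms: none
Why: Organocatalytic enantioselective α-arylation of an aldehyde with a quinone, in which the E-anti enamine of the ring-opened lactol adds to C5 of 12 (β to the C1 carbonyl, the one not deactivated by the vinylogous-ester methoxy group) and the adduct aromatises to the hydroquinone, so the quinone acts as an aryl cation equivalent; the bulky diphenyl(silyloxy)methyl group of the (S)-catalyst blocks one enamine face so the quinone bonds from the other and gives the (R) centre, which hemiacetal formation and in-flask borohydride reduction protect from racemisation.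

Step 7
Reactants: 14 (2R)-2-(2,5-dihydroxy-4-methoxy-3-prenylphenyl)-3-(6-hydroxy-2,4-dimethoxy-3-prenylphenyl)propan-1-ol
Product: 15 2-[(2R)-1-hydroxy-3-(6-hydroxy-2,4-dimethoxy-3-prenylphenyl)propan-2-yl]-5-methoxy-6-prenyl-1,4-benzoquinone
Conditions: Ag2O (2 equiv), Na2SO4, Et2O, rt, 1 h
Reagents that add atoms: none
Why: Mild hydroquinone-to-quinone oxidation leaves the ring A monophenol, the primary alcohol and the alkenes alone, and removes the ring B ortho-hydroxyl that would otherwise compete in the ring closure.

Step 8
Reactants: 15 2-[(2R)-1-hydroxy-3-(6-hydroxy-2,4-dimethoxy-3-prenylphenyl)propan-2-yl]-5-methoxy-6-prenyl-1,4-benzoquinone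
Product: 16 2-[(3R)-5,7-dimethoxy-6-prenylchroman-3-yl]-5-methoxy-6-prenyl-1,4-benzoquinone
Conditions: PPh3 (1.3 equiv) and DIAD (1.3 equiv) premixed in THF at 0 °C; then 15 added slowly (0.01 M), 0 °C to rt
Reagents that add atoms: none
Why: Intramolecular Mitsunobu etherification (6-exo-tet attack of the ring A phenoxide on the activated primary carbon) closes ring C without touching the adjacent stereocentre; preforming the betaine keeps free phosphine away from the quinone, whose only unsubstituted position is β to the deactivated vinylogous-ester carbonyl.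

Step 9
Reactants: 16 2-[(3R)-5,7-dimethoxy-6-prenylchroman-3-yl]-5-methoxy-6-prenyl-1,4-benzoquinone
Product: 17 2-[(3R)-5,7-dimethoxy-6-prenylchroman-3-yl]-5-hydroxy-6-prenyl-1,4-benzoquinone
Conditions: NaOH (1 M aq, 3 equiv), MeOH/THF, 0 °C, argon; then cold 1 M HCl to pH 3
Reagents that add atoms: sodium hydroxide, [Na+].[OH-]
Why: Addition–elimination hydrolysis of the quinone vinylogous methyl ester (the aryl methyl ethers are inert) gives the base-stable hydroxyquinone anion, which is less prone to γ-deprotonation at C3, and cold dilute acid releases the target without cyclising the ortho-prenyl group.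

## Compound list

1 | 1,3-dimethoxybenzene | COc1cccc(OC)c1 | starting material
2 | prenyl bromide (1-bromo-3-methylbut-2-ene) | CC(C)=CCBr | starting material
3 | 2,6-dimethoxyphenyllithium | [Li]c1c(OC)cccc1OC | intermediate
4 | 1,3-dimethoxy-2-prenylbenzene | COc1cccc(OC)c1CC=C(C)C | intermediate
5 | 2-(3,5-dimethoxy-4-prenylphenyl)-4,4,5,5-tetramethyl-1,3,2-dioxaborolane | COc1cc(cc(OC)c1CC=C(C)C)B1OC(C)(C)C(C)(C)O1 | intermediate
6 | 3,5-dimethoxy-4-prenylphenol | COc1cc(O)cc(OC)c1CC=C(C)C | intermediate
7 | acrolein (prop-2-enal) | C=CC=O | starting material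
8 | 5,7-dimethoxy-6-prenylchroman-2-ol (lactol of 3-(6-hydroxy-2,4-dimethoxy-3-prenylphenyl)propanal, C2 epimers) | COc1cc2OC(O)CCc2c(OC)c1CC=C(C)C | intermediate
9 | 1,2,4-trimethoxybenzene | COc1ccc(OC)c(OC)c1 | starting material
10 | 2,3,6-trimethoxyphenyllithium | [Li]c1c(OC)c(OC)ccc1OC | intermediate
11 | 1,2,4-trimethoxy-3-prenylbenzene | COc1ccc(OC)c(CC=C(C)C)c1OC | intermediate
12 | 2-methoxy-3-prenyl-1,4-benzoquinone | COC1=C(CC=C(C)C)C(=O)C=CC1=O | intermediate
13 | (3R)-3-[(6-hydroxy-2,4-dimethoxy-3-prenylphenyl)methyl]-6-methoxy-7-prenyl-2,3-dihydrobenzofuran-2,5-diol (C2 epimers, in equilibrium with the open aldehyde and the chroman-2-ol form) | COc1cc(O)c(c(OC)c1CC=C(C)C)C[C@H]1C(O)Oc2c1cc(O)c(OC)c2CC=C(C)C | intermediate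
14 | (2R)-2-(2,5-dihydroxy-4-methoxy-3-prenylphenyl)-3-(6-hydroxy-2,4-dimethoxy-3-prenylphenyl)propan-1-ol | COc1cc(O)c(c(OC)c1CC=C(C)C)C[C@H](c1cc(O)c(OC)c(CC=C(C)C)c1O)CO | intermediate
15 | 2-[(2R)-1-hydroxy-3-(6-hydroxy-2,4-dimethoxy-3-prenylphenyl)propan-2-yl]-5-methoxy-6-prenyl-1,4-benzoquinone | COc1cc(O)c(c(OC)c1CC=C(C)C)C[C@H](C1=CC(=O)C(OC)=C(CC=C(C)C)C1=O)CO | intermediate
16 | 2-[(3R)-5,7-dimethoxy-6-prenylchroman-3-yl]-5-methoxy-6-prenyl-1,4-benzoquinone | COc1cc2c(c(OC)c1CC=C(C)C)C[C@H](C1=CC(=O)C(OC)=C(CC=C(C)C)C1=O)CO2 | intermediate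
17 | 2-[(3R)-5,7-dimethoxy-6-prenylchroman-3-yl]-5-hydroxy-6-prenyl-1,4-benzoquinone | COc1cc2c(c(OC)c1CC=C(C)C)C[C@H](C1=CC(=O)C(O)=C(CC=C(C)C)C1=O)CO2 | target

## Step count and risks

Total step count: 9. Longest linear sequence: 7 (steps 1, 2, 3, 6, 7, 8, 9); steps 4 and 5 form the convergent quinone branch.

**Step 6 is the most likely to fail.** The lactol must open to enter the enamine cycle, quinone 12 is a weaker acceptor than benzoquinone, and it can also oxidise the product hydroquinone or trap the amine catalyst; the ee may suffer if the reaction has to be run warmer. The fallback sets out from 8 and 12 and comes back at 14. It keeps the same bond construction but moves stereocontrol to a resolution. The coupling is run with pyrrolidine (20 mol%) and AcOH in EtOH at rt, followed by NaBH4, to give the racemic hydroquinone alcohol F1. Acylation with Burkholderia cepacia lipase and vinyl acetate in MTBE at 30 °C, stopped slightly past half conversion, converts the (S)-enantiomer into the (S)-configured primary acetate F2. The unreacted (R)-alcohol is 14 (at most half of the material) and continues with step 7. The enantiopreference of the enzyme must be confirmed on the first run.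

**Step 8 is second.** Triphenylphosphine may add to or reduce the quinone before the betaine activates the alcohol. The fallback sets out from hemiacetal 13, isolated by leaving out the borohydride in step 6, and comes back at 16. Oxidation with Ag2O in Et2O gives the quinone lactol F3, in which only the ring A hydroxyl can hold the aldehyde, as a 3-quinonyl chroman-2-ol. Ionic reduction of this lactol with Et3SiH and BF3·OEt2 in CH2Cl2 at −78 °C removes the anomeric hydroxyl and gives 16 directly, with no phosphine present. The temperature must stay low so that the oxocarbenium ion does not lose the C3 proton and racemise.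

**Step 3 is third.** Acrolein can oligomerise, the lactol can be alkylated a second time at C8, and O-alkylation can compete. The fallback sets out from 6 and comes back at 8. Ortho-formylation (MgCl2, Et3N, paraformaldehyde, MeCN, reflux) gives the salicylaldehyde F4. Wittig reaction with Ph3P=CHCHO in toluene at 80 °C gives the (E)-2-hydroxycinnamaldehyde F5. Organocatalytic conjugate transfer hydrogenation (Hantzsch ester, dibenzylammonium trifluoroacetate, THF, rt) reduces only the enal double bond, and the saturated aldehyde closes to lactol 8.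

## Further compounds

F1 | step 6 | racemic 2-(2,5-dihydroxy-4-methoxy-3-prenylphenyl)-3-(6-hydroxy-2,4-dimethoxy-3-prenylphenyl)propan-1-ol | COc1cc(O)c(c(OC)c1CC=C(C)C)CC(c1cc(O)c(OC)c(CC=C(C)C)c1O)CO
F2 | step 6 | (2S)-2-(2,5-dihydroxy-4-methoxy-3-prenylphenyl)-3-(6-hydroxy-2,4-dimethoxy-3-prenylphenyl)propyl acetate | COc1cc(O)c(c(OC)c1CC=C(C)C)C[C@@H](c1cc(O)c(OC)c(CC=C(C)C)c1O)COC(C)=O
F3 | step 8 | 2-[(3R)-2-hydroxy-5,7-dimethoxy-6-prenylchroman-3-yl]-5-methoxy-6-prenyl-1,4-benzoquinone (C2 epimers) | COc1cc2c(c(OC)c1CC=C(C)C)C[C@H](C1=CC(=O)C(OC)=C(CC=C(C)C)C1=O)C(O)O2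
F4 | step 3 | 6-hydroxy-2,4-dimethoxy-3-prenylbenzaldehyde | COc1cc(O)c(C=O)c(OC)c1CC=C(C)C
F5 | step 3 | (2E)-3-(6-hydroxy-2,4-dimethoxy-3-prenylphenyl)prop-2-enal | COc1cc(O)c(/C=C/C=O)c(OC)c1CC=C(C)C
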